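1. We read at 12 min, so target made early stands in reagent until then. How many lifetimes of target fit into that time?

| flask | starting material | reagent | time | remark |
|---|---|---|---|---|
| oak | 0.048 M | 0.144 M (fed, over 12.0 min) | 12 min | a stirred flask in which reagent is dosed at a steady rate over 12.0 min without added volume, worked up at 12 min |
| elm | 0.048 M | 0.144 M |  | one stirred flow tank at steady state, fed with the mixture as stated, mean residence time 12 min |
| maple | 0.048 M (fed, over 12.0 min) | 0.144 M | 12 min | a stirred flask in which starting material is dosed at a steady rate over 12.0 min without added volume, worked up at 12 min |
| ash | 0.048 M | 0.144 M | 12 min | everything together in a closed stirred flask, run for 12 min |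

- the set-up with the highest amount of target at the outlet or at the end, in percent of the starting material put in ("none" if the first two lie within 2 percentage points) (oak / elm / maple / ash / none)
- amount of target at the outlet or at the end, in percent of the starting material put in, oak
- amount of target at the outlet or at the end, in percent of the starting material put in, elm
- amount of target at the outlet or at the end, in percent of the starting material put in, maple
- amount of target at the outlet or at the end, in percent of the starting material put in, ash

- the stated concentrations are those of everything mixed, before any reaction; amounts are the same in each set-up
- the feed brings no volume worth counting
- run time (oak): 12 min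

    starting material + reagent → intermediate A (k1 = 2.6 /M/min)
    starting material + reagent ⇌ intermediate B (K2 = 41 /M, k2 = 1.4 /M/min)
    intermediate A ⇌ intermediate C (K3 = 0.75, k3 = 0.028 /min)
    intermediate A ⇌ intermediate D (K4 = 2.5, k4 = 0.31 /min)
    intermediate B → target (k5 = 0.40 /min)
    intermediate C ⇌ target (K6 = 0.47, k6 = 0.0096 /min)
    reagent + target → over-reaction product (k7 = 1.4 /M/min)

2. Starting material splits at reagent, and a share 0.350, about a third, goes to intermediate B. Intermediate B falls back at 0.0341 /min, slower than it goes on at 0.40 /min, so we count that share as reaching target.

3. One equivalent spent leaves 66.7% of the reagent charge, and at that level target is burnt in a pseudo-first-order way. The burn number, target lifetimes per reading time at that level, is 1.61. Above 1, more than one lifetime of target fits into the reading time.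

4. Target arrives after a lag 4.24 min. Our reckoning for ash, with the lag taken off the exposure, gives 12.3%. For oak, reagent climbs during the run, so we take half of the burn number: 15.6%. For maple, target is born evenly during the feed: 14.1%. For elm, the tank form, with unfinished conversion counted, gives 9.11%.

5. One number was not enough: the burn number is the same in our four reckonings, and they part through the form each adds for exposure, lag or unfinished conversion. We pick oak.

6. The forecast says oak, with 14.5% for oak, 7.8% for elm, 11.3% for maple and 11.9% for ash: “Dosing reagent keeps it low while target forms”. It puts ash above maple; we put maple above ash.

7. The simulation gives oak: oak 14.8%, elm 8.08%, maple 10.7%, ash 10.9%.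

Oak leads ash by 3.9 percentage points. The forecast fails once ash comes within 2 points of oak, for then the answer is none. Read at 120 min, oak stands at 0.710% and ash at 0.704%, which is within that margin. Of ash's target and over-reaction product together, 36.9% is target; the lag-corrected burn number gave 35.3%. Intermediate C's forward half-life by its step to target, 72 min, is longer than the reading time, and ash ends with 7.99% as intermediate C. Maple read at 30 min: the burn number grows to 4.03, and the even-birth survivors, burnt on after the feed, give 2.73%. The simulation gives 3.26%.

Its constants are assumed; no experiment stands behind them.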